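## Retrosynthetic overview

1. Global deprotection comes last. The lactone C3–CH2Ar bond is cut to give an (R)-4-(arylmethyl)butyrolactone carrying the dihydrobenzofuran arm and a benzylic bromide carrying the open 1,3-diol arm; they are joined by trans-selective enolate alkylation.
2. The butyrolactone ring comes from an Evans succinate imide that is alkylated with the dihydrobenzofuran benzylic bromide, then reduced and lactonised.
3. The open arm (anti 1,2-diarylpropane-1,3-diol) comes from a Mg-catalysed Evans anti-aldol of an arylacetyl imide (made from methyl vanillate by Claisen rearrangement) with O-benzylvanillin.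
4. The dihydrobenzofuran ring O1–C2–C3–C3a–C7a is made by oxidative ring contraction of the six-membered pyranone ring of a (2S)-flavanone. The enabling feature is that C3 carries both the ring-fusion aryl carbon C3a and an exocyclic one-carbon unit (the CH2OH carbon) next to the O-benzylic C2. This is the 1,2-aryl-shift isomer of a 2-arylchroman-4-one, whose carbonyl carbon becomes the CH2OH carbon.
5. Ring order: pyranone ring of a chromone (C2 then set by asymmetric conjugate arylation), then the contracted dihydrofuran ring, then the butyrolactone ring.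

Key step: step 4

Assumption: the sense of induction follows the accepted models, i.e. (R)-t-BuPyOx gives the (2S)-flavanone by analogy with cyclic enones, and the chelated Z-enolates of the 4-benzyloxazolidinones react on the face opposite the benzyl group in steps 10 and 17.

## Route

Step 1
Reactants: 1 1-(2-hydroxy-3-methoxyphenyl)ethan-1-one
Product: 2 1-(5-bromo-2-hydroxy-3-methoxyphenyl)ethan-1-one
Conditions: NBS, MeCN, 0 °C to rt
Reagents that add atoms: N-bromosuccinimide (O=C1CCC(=O)N1Br)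
Why: Electrophilic aromatic bromination should go para to the free phenol (C5'), both ortho positions being blocked, while the hydrogen-bonded acetyl group is left alone.

Step 2
Reactants: 2 1-(5-bromo-2-hydroxy-3-methoxyphenyl)ethan-1-one
Product: 4 6-bromo-8-methoxy-4H-chromen-4-one, via enaminone 3 (not isolated)
Conditions: DMF-DMA, 100 °C; then conc. HCl, CH2Cl2, 40 °C
Reagents that add atoms: N,N-dimethylformamide dimethyl acetal (COC(OC)N(C)C)
Why: Condensation of the methyl ketone with the amide acetal, then acid-mediated oxa-Michael addition and loss of dimethylamine, is the standard chromone synthesis from 2'-hydroxyacetophenones.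

Step 3
Reactants: 4 6-bromo-8-methoxy-4H-chromen-4-one; 5 [4-(benzyloxy)-3-methoxyphenyl]boronic acid
Product: 6 (2S)-2-[4-(benzyloxy)-3-methoxyphenyl]-6-bromo-8-methoxychroman-4-one
Conditions: Pd(OCOCF3)2 (5 mol %), (R)-t-BuPyOx (6 mol %), NH4PF6, H2O, ClCH2CH2Cl, 60 °C
Reagents that add atoms: none
Why: Pd(II)/pyridine-oxazoline-catalysed asymmetric conjugate addition of arylboronic acids to chromones (Hayashi–Miyaura-type 1,4-arylation) should set C2 (S) under ligand control, and phosphine-free Pd(II) should leave the aryl bromide intact.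

Step 4
Reactants: 6 (2S)-2-[4-(benzyloxy)-3-methoxyphenyl]-6-bromo-8-methoxychroman-4-one
Product: 7 methyl (2S,3S)-2-[4-(benzyloxy)-3-methoxyphenyl]-5-bromo-7-methoxy-2,3-dihydrobenzofuran-3-carboxylate (2,3-trans)
Conditions: PhI(OAc)2 (1.2 equiv), conc. H2SO4 (0.5 equiv), HC(OMe)3, 0 °C to rt
Reagents that add atoms: trimethyl orthoformate (COC(OC)OC)
Why: Acid and orthoformate convert the C4 ketone into its dimethyl ketal/methyl enol ether, PhI(OAc)2 attacks C3 of the enol ether on the face opposite the C2 aryl group, and the pseudo-equatorial C3–I(III) bond, antiperiplanar to the C4–C4a ring bond, is displaced by a 1,2-shift of the aryl carbon C4a from C4 to C3 with loss of iodobenzene, the dimethoxycarbenium ion left at the former C4 collapsing to the methyl ester. The closest known reaction type is the iodine(III)- or thallium(III)-mediated oxidative ring contraction of flavanones to trans-2-aryl-2,3-dihydrobenzofuran-3-carboxylates, a semipinacol-type (quasi-Favorskii) 1,2-aryl shift. The six-membered pyranone ring is contracted to the five-membered ring O1–C2–C3–C3a–C7a by forming the C3–C3a bond through a spiro phenonium-type (3-exo-tet) transition structure while C4–C4a breaks, and no other ring is closed. C2 is not touched and should keep its S configuration because the ketone is masked as the ketal before a retro-oxa-Michael opening can occur, and the new centre C3 is set by C2, since iodination anti to the aryl group followed by migration with inversion places the ester trans to the aryl group, which is also the thermodynamically preferred arrangement. The step needs migration of the ring-fusion carbon C4a instead of migration of the C2 aryl group (isoflavone) or elimination (flavone); this is secured by the diequatorial half-chair, which aligns only the C4–C4a bond with the leaving group, by the push of the two methoxy groups on C4 and by the ring oxygen ortho to C4a, which raises the migratory aptitude of that carbon.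

Step 5
Reactants: 7 methyl (2S,3S)-2-[4-(benzyloxy)-3-methoxyphenyl]-5-bromo-7-methoxy-2,3-dihydrobenzofuran-3-carboxylate
Product: 8 [(2S,3R)-2-[4-(benzyloxy)-3-methoxyphenyl]-5-bromo-7-methoxy-2,3-dihydrobenzofuran-3-yl]methanol
Conditions: DIBAL-H (2.5 equiv), CH2Cl2, −78 to 0 °C; Rochelle salt
Reagents that add atoms: none
Why: DIBAL-H reduces the ester to the primary alcohol under non-basic conditions, so β-elimination of the aryloxide, epimerisation at C3 and loss of the aryl bromide should all be avoided.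

Step 6
Reactants: 8 [(2S,3R)-2-[4-(benzyloxy)-3-methoxyphenyl]-5-bromo-7-methoxy-2,3-dihydrobenzofuran-3-yl]methanol
Product: 9 tert-butyl{[(2S,3R)-2-[4-(benzyloxy)-3-methoxyphenyl]-5-bromo-7-methoxy-2,3-dihydrobenzofuran-3-yl]methoxy}diphenylsilane
Conditions: TBDPSCl, imidazole, DMF, rt
Reagents that add atoms: tert-butylchlorodiphenylsilane (CC(C)(C)[Si](Cl)(c1ccccc1)c1ccccc1)
Why: Standard silylation of a primary alcohol; the TBDPS ether should survive the organolithium, hydride, enolate and acid-catalysed lactonisation steps that follow.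

Step 7
Reactants: 9 tert-butyl{[(2S,3R)-2-[4-(benzyloxy)-3-methoxyphenyl]-5-bromo-7-methoxy-2,3-dihydrobenzofuran-3-yl]methoxy}diphenylsilane
Product: 11 [(2S,3R)-2-[4-(benzyloxy)-3-methoxyphenyl]-3-[(tert-butyldiphenylsilyloxy)methyl]-7-methoxy-2,3-dihydrobenzofuran-5-yl]methanol, via aldehyde 10 (not isolated)
Conditions: n-BuLi, THF, −78 °C; DMF, −78 to 0 °C; then MeOH, NaBH4, 0 °C
Reagents that add atoms: N,N-dimethylformamide (CN(C)C=O)
Why: Bromine–lithium exchange is faster than any deprotonation at −78 °C, the aryllithium is formylated by DMF (Bouveault formylation) and the crude aldehyde is reduced by borohydride in the same flask.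

Step 8
Reactants: 11 [(2S,3R)-2-[4-(benzyloxy)-3-methoxyphenyl]-3-[(tert-butyldiphenylsilyloxy)methyl]-7-methoxy-2,3-dihydrobenzofuran-5-yl]methanol
Product: 12 (2S,3R)-2-[4-(benzyloxy)-3-methoxyphenyl]-5-(bromomethyl)-3-[(tert-butyldiphenylsilyloxy)methyl]-7-methoxy-2,3-dihydrobenzofuran
Conditions: CBr4, PPh3, CH2Cl2, 0 °C (used crude)
Reagents that add atoms: carbon tetrabromide (BrC(Br)(Br)Br)
Why: The Appel reaction converts the electron-rich benzylic alcohol into the bromide under neutral conditions that should spare the silyl ether and the benzylic ether at C2.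

Step 9
Reactants: 13 4-(tert-butoxy)-4-oxobutanoic acid; 14 (R)-4-benzyloxazolidin-2-one
Product: 16 tert-butyl 4-[(4R)-4-benzyl-2-oxooxazolidin-3-yl]-4-oxobutanoate, via mixed pivalic anhydride 15 (not isolated)
Conditions: PivCl, Et3N, THF, −20 °C; then 14, LiCl, rt
Reagents that add atoms: none
Why: N-Acylation of the oxazolidinone through the mixed pivalic anhydride (LiCl/Et3N procedure) occurs at the unhindered carbonyl of the anhydride.

Step 10
Reactants: 16 tert-butyl 4-[(4R)-4-benzyl-2-oxooxazolidin-3-yl]-4-oxobutanoate; 12 (2S,3R)-2-[4-(benzyloxy)-3-methoxyphenyl]-5-(bromomethyl)-3-[(tert-butyldiphenylsilyloxy)methyl]-7-methoxy-2,3-dihydrobenzofuran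
Product: 17 tert-butyl (3R)-4-[(4R)-4-benzyl-2-oxooxazolidin-3-yl]-3-{[(2S,3R)-2-[4-(benzyloxy)-3-methoxyphenyl]-3-[(tert-butyldiphenylsilyloxy)methyl]-7-methoxy-2,3-dihydrobenzofuran-5-yl]methyl}-4-oxobutanoate
Conditions: NaHMDS, THF, −78 °C; then 12, −78 to −40 °C
Reagents that add atoms: none
Why: Evans asymmetric alkylation: the imide α-position is enolised selectively over the tert-butyl ester, and the chelated sodium Z-enolate is benzylated on the face opposite the auxiliary benzyl group, which sets the (R) centre that becomes C4 of the lactone.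

Step 11
Reactants: 17 tert-butyl (3R)-4-[(4R)-4-benzyl-2-oxooxazolidin-3-yl]-3-{[(2S,3R)-2-[4-(benzyloxy)-3-methoxyphenyl]-3-[(tert-butyldiphenylsilyloxy)methyl]-7-methoxy-2,3-dihydrobenzofuran-5-yl]methyl}-4-oxobutanoate
Product: 19 (4R)-4-{[(2S,3R)-2-[4-(benzyloxy)-3-methoxyphenyl]-3-[(tert-butyldiphenylsilyloxy)methyl]-7-methoxy-2,3-dihydrobenzofuran-5-yl]methyl}dihydrofuran-2(3H)-one, via hydroxy ester 18 (not isolated)
Conditions: LiBH4, MeOH (1 equiv), THF, 0 °C; then p-TsOH·H2O (cat.), toluene, 80 °C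
Reagents that add atoms: none
Why: LiBH4 cleaves the imide reductively to the primary alcohol without touching the tert-butyl ester, and acid-catalysed transesterification then closes the γ-lactone (5-exo-trig) without affecting the stereocentre.

Step 12
Reactants: 20 methyl 4-hydroxy-3-methoxybenzoate
Product: 21 methyl 4-(allyloxy)-3-methoxybenzoate
Conditions: allyl bromide, K2CO3, acetone, reflux
Reagents that add atoms: allyl bromide (C=CCBr)
Why: Williamson O-allylation of the phenol.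

Step 13
Reactants: 21 methyl 4-(allyloxy)-3-methoxybenzoate
Product: 22 methyl 3-allyl-4-hydroxy-5-methoxybenzoate
Conditions: PhNEt2, 200 °C
Reagents that add atoms: none
Why: Aromatic Claisen rearrangement delivers the allyl group to the only free ortho position, and tautomerisation restores the phenol.

Step 14
Reactants: 22 methyl 3-allyl-4-hydroxy-5-methoxybenzoate
Product: 23 methyl 3-allyl-4-(benzyloxy)-5-methoxybenzoate
Conditions: BnBr, K2CO3, DMF, rt
Reagents that add atoms: benzyl bromide (BrCc1ccccc1)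
Why: Williamson O-benzylation of the hindered phenol.

Step 15
Reactants: 23 methyl 3-allyl-4-(benzyloxy)-5-methoxybenzoate
Product: 25 2-[2-(benzyloxy)-3-methoxy-5-(methoxycarbonyl)phenyl]acetic acid, via arylacetaldehyde 24 (not isolated)
Conditions: O3, CH2Cl2/MeOH, −78 °C; Me2S; then NaClO2, NaH2PO4, 2-methyl-2-butene, t-BuOH/H2O, rt
Reagents that add atoms: ozone ([O-][O+]=O); sodium chlorite ([Na+].[O-]Cl=O)
Why: Ozonolysis at −78 °C cleaves only the terminal alkene, and Pinnick oxidation of the crude aldehyde gives the acid without touching the benzyl ether or the methyl ester.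

Step 16
Reactants: 25 2-[2-(benzyloxy)-3-methoxy-5-(methoxycarbonyl)phenyl]acetic acid; 26 (S)-4-benzyloxazolidin-2-one
Product: 28 methyl 3-{2-[(4S)-4-benzyl-2-oxooxazolidin-3-yl]-2-oxoethyl}-4-(benzyloxy)-5-methoxybenzoate, via mixed pivalic anhydride 27 (not isolated)
Conditions: PivCl, Et3N, THF, −20 °C; then 26, LiCl, rt
Reagents that add atoms: none
Why: N-Acylation of the oxazolidinone through the mixed pivalic anhydride, as in step 9.

Step 17
Reactants: 28 methyl 3-{2-[(4S)-4-benzyl-2-oxooxazolidin-3-yl]-2-oxoethyl}-4-(benzyloxy)-5-methoxybenzoate; 29 4-(benzyloxy)-3-methoxybenzaldehyde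
Product: 31 methyl 3-{(2R,3S)-1-[(4S)-4-benzyl-2-oxooxazolidin-3-yl]-3-[4-(benzyloxy)-3-methoxyphenyl]-3-hydroxy-1-oxopropan-2-yl}-4-(benzyloxy)-5-methoxybenzoate (anti), via trimethylsilyl ether 30 (not isolated)
Conditions: MgCl2 (20 mol %), Et3N, TMSCl, EtOAc, rt; then 1 M HCl, THF, rt
Reagents that add atoms: none
Why: Mg-halide-catalysed direct anti-aldol of N-acyloxazolidinones: soft enolisation gives the chelated Z-enolate, which should add to the non-enolisable aromatic aldehyde through a boat transition state on the face opposite the auxiliary benzyl group, giving the anti (2R,3S) adduct that is trapped as its silyl ether.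

Step 18
Reactants: 31 methyl 3-{(2R,3S)-1-[(4S)-4-benzyl-2-oxooxazolidin-3-yl]-3-[4-(benzyloxy)-3-methoxyphenyl]-3-hydroxy-1-oxopropan-2-yl}-4-(benzyloxy)-5-methoxybenzoate
Product: 32 methyl 4-(benzyloxy)-3-{(1S,2S)-1-[4-(benzyloxy)-3-methoxyphenyl]-1,3-dihydroxypropan-2-yl}-5-methoxybenzoate
Conditions: LiBH4, MeOH (1 equiv), THF, 0 °C
Reagents that add atoms: none
Why: Reductive removal of the auxiliary; the imide carbonyl should be reduced much faster than the electron-rich methyl benzoate, and both stereocentres are untouched.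

Step 19
Reactants: 32 methyl 4-(benzyloxy)-3-{(1S,2S)-1-[4-(benzyloxy)-3-methoxyphenyl]-1,3-dihydroxypropan-2-yl}-5-methoxybenzoate
Product: 33 methyl 4-(benzyloxy)-3-{(1S,2S)-1-[4-(benzyloxy)-3-methoxyphenyl]-1,3-bis(tert-butyldimethylsilyloxy)propan-2-yl}-5-methoxybenzoate
Conditions: TBSOTf, 2,6-lutidine, CH2Cl2, −78 to 0 °C
Reagents that add atoms: tert-butyldimethylsilyl triflate (CC(C)(C)[Si](C)(C)OS(=O)(=O)C(F)(F)F)
Why: The silyl triflate silylates both the primary and the hindered secondary benzylic alcohol under buffered conditions that should not ionise the benzylic position.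

Step 20
Reactants: 33 methyl 4-(benzyloxy)-3-{(1S,2S)-1-[4-(benzyloxy)-3-methoxyphenyl]-1,3-bis(tert-butyldimethylsilyloxy)propan-2-yl}-5-methoxybenzoate
Product: 34 {4-(benzyloxy)-3-[(1S,2S)-1-[4-(benzyloxy)-3-methoxyphenyl]-1,3-bis(tert-butyldimethylsilyloxy)propan-2-yl]-5-methoxyphenyl}methanol
Conditions: DIBAL-H, CH2Cl2, −78 °C; Rochelle salt
Reagents that add atoms: none
Why: DIBAL-H reduces the benzoate to the benzylic alcohol without affecting silyl or benzyl ethers.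

Step 21
Reactants: 34 {4-(benzyloxy)-3-[(1S,2S)-1-[4-(benzyloxy)-3-methoxyphenyl]-1,3-bis(tert-butyldimethylsilyloxy)propan-2-yl]-5-methoxyphenyl}methanol
Product: 35 (1S,2S)-2-[2-(benzyloxy)-5-(bromomethyl)-3-methoxyphenyl]-1-[4-(benzyloxy)-3-methoxyphenyl]-1,3-bis(tert-butyldimethylsilyloxy)propane
Conditions: CBr4, PPh3, CH2Cl2, 0 °C (used crude)
Reagents that add atoms: carbon tetrabromide (BrC(Br)(Br)Br)
Why: Appel bromination of the primary benzylic alcohol under neutral conditions that should leave the two silyl ethers in place.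

Step 22
Reactants: 19 (4R)-4-{[(2S,3R)-2-[4-(benzyloxy)-3-methoxyphenyl]-3-[(tert-butyldiphenylsilyloxy)methyl]-7-methoxy-2,3-dihydrobenzofuran-5-yl]methyl}dihydrofuran-2(3H)-one; 35 (1S,2S)-2-[2-(benzyloxy)-5-(bromomethyl)-3-methoxyphenyl]-1-[4-(benzyloxy)-3-methoxyphenyl]-1,3-bis(tert-butyldimethylsilyloxy)propane
Product: 36 (3R,4R)-3-{4-(benzyloxy)-3-[(1S,2S)-1-[4-(benzyloxy)-3-methoxyphenyl]-1,3-bis(tert-butyldimethylsilyloxy)propan-2-yl]-5-methoxybenzyl}-4-{[(2S,3R)-2-[4-(benzyloxy)-3-methoxyphenyl]-3-[(tert-butyldiphenylsilyloxy)methyl]-7-methoxy-2,3-dihydrobenzofuran-5-yl]methyl}dihydrofuran-2(3H)-one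
Conditions: LiHMDS, THF, −78 °C; then 35, DMPU, −78 to −30 °C
Reagents that add atoms: none
Why: Alkylation of the lithium enolate of a 4-substituted butyrolactone occurs anti to the C4 substituent, which should give the 3,4-trans (3R,4R) dibenzylbutyrolactone, the standard lignan-lactone union.

Step 23
Reactants: 36 (3R,4R)-3-{4-(benzyloxy)-3-[(1S,2S)-1-[4-(benzyloxy)-3-methoxyphenyl]-1,3-bis(tert-butyldimethylsilyloxy)propan-2-yl]-5-methoxybenzyl}-4-{[(2S,3R)-2-[4-(benzyloxy)-3-methoxyphenyl]-3-[(tert-butyldiphenylsilyloxy)methyl]-7-methoxy-2,3-dihydrobenzofuran-5-yl]methyl}dihydrofuran-2(3H)-one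
Product: 37 (3R,4R)-3-{4-(benzyloxy)-3-[(1S,2S)-1-[4-(benzyloxy)-3-methoxyphenyl]-1,3-dihydroxypropan-2-yl]-5-methoxybenzyl}-4-{[(2S,3R)-2-[4-(benzyloxy)-3-methoxyphenyl]-3-(hydroxymethyl)-7-methoxy-2,3-dihydrobenzofuran-5-yl]methyl}dihydrofuran-2(3H)-one
Conditions: HF·pyridine, pyridine, THF, 0 °C to rt
Reagents that add atoms: none
Why: Buffered fluoride cleaves all three silyl ethers without opening the lactone or ionising the benzylic positions.

Step 24
Reactants: 37 (3R,4R)-3-{4-(benzyloxy)-3-[(1S,2S)-1-[4-(benzyloxy)-3-methoxyphenyl]-1,3-dihydroxypropan-2-yl]-5-methoxybenzyl}-4-{[(2S,3R)-2-[4-(benzyloxy)-3-methoxyphenyl]-3-(hydroxymethyl)-7-methoxy-2,3-dihydrobenzofuran-5-yl]methyl}dihydrofuran-2(3H)-one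
Product: 38 (3R,4R)-3-{3-[(1S,2S)-1,3-dihydroxy-1-(4-hydroxy-3-methoxyphenyl)propan-2-yl]-4-hydroxy-5-methoxybenzyl}-4-{[(2S,3R)-2-(4-hydroxy-3-methoxyphenyl)-3-(hydroxymethyl)-7-methoxy-2,3-dihydrobenzofuran-5-yl]methyl}dihydrofuran-2(3H)-one (CNP0186558.2)
Conditions: H2 (1 atm), 10% Pd/C, EtOAc/MeOH, rt, stopped at full debenzylation
Reagents that add atoms: none
Why: Hydrogenolysis of aryl benzyl ethers under neutral conditions is much faster than cleavage of the dihydrobenzofuran C2–O bond or of the free benzylic alcohol, so the three phenols should be released selectively.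

## Compound list

1 | 1-(2-hydroxy-3-methoxyphenyl)ethan-1-one | CC(=O)c1cccc(OC)c1O | starting material
2 | 1-(5-bromo-2-hydroxy-3-methoxyphenyl)ethan-1-one | CC(=O)c1cc(Br)cc(OC)c1O | intermediate
3 | (E)-1-(5-bromo-2-hydroxy-3-methoxyphenyl)-3-(dimethylamino)prop-2-en-1-one | CN(C)/C=C/C(=O)c1cc(Br)cc(OC)c1O | intermediate
4 | 6-bromo-8-methoxy-4H-chromen-4-one | O=c1ccoc2c(OC)cc(Br)cc12 | intermediate
5 | [4-(benzyloxy)-3-methoxyphenyl]boronic acid | COc1cc(B(O)O)ccc1OCc1ccccc1 | starting material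
6 | (2S)-2-[4-(benzyloxy)-3-methoxyphenyl]-6-bromo-8-methoxychroman-4-one | O=C1C[C@@H](c2ccc(OCc3ccccc3)c(OC)c2)Oc2c(OC)cc(Br)cc21 | intermediate
7 | methyl (2S,3S)-2-[4-(benzyloxy)-3-methoxyphenyl]-5-bromo-7-methoxy-2,3-dihydrobenzofuran-3-carboxylate | Brc1cc(OC)c2c(c1)[C@H](C(=O)OC)[C@@H](c1ccc(OCc3ccccc3)c(OC)c1)O2 | intermediate
8 | [(2S,3R)-2-[4-(benzyloxy)-3-methoxyphenyl]-5-bromo-7-methoxy-2,3-dihydrobenzofuran-3-yl]methanol | Brc1cc(OC)c2c(c1)[C@H](CO)[C@@H](c1ccc(OCc3ccccc3)c(OC)c1)O2 | intermediate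
9 | tert-butyl{[(2S,3R)-2-[4-(benzyloxy)-3-methoxyphenyl]-5-bromo-7-methoxy-2,3-dihydrobenzofuran-3-yl]methoxy}diphenylsilane | Brc1cc(OC)c2c(c1)[C@H](CO[Si](c1ccccc1)(c1ccccc1)C(C)(C)C)[C@@H](c1ccc(OCc3ccccc3)c(OC)c1)O2 | intermediate
10 | (2S,3R)-2-[4-(benzyloxy)-3-methoxyphenyl]-3-[(tert-butyldiphenylsilyloxy)methyl]-7-methoxy-2,3-dihydrobenzofuran-5-carbaldehyde | O=Cc1cc(OC)c2c(c1)[C@H](CO[Si](c1ccccc1)(c1ccccc1)C(C)(C)C)[C@@H](c1ccc(OCc3ccccc3)c(OC)c1)O2 | intermediate
11 | [(2S,3R)-2-[4-(benzyloxy)-3-methoxyphenyl]-3-[(tert-butyldiphenylsilyloxy)methyl]-7-methoxy-2,3-dihydrobenzofuran-5-yl]methanol | OCc1cc(OC)c2c(c1)[C@H](CO[Si](c1ccccc1)(c1ccccc1)C(C)(C)C)[C@@H](c1ccc(OCc3ccccc3)c(OC)c1)O2 | intermediate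
12 | (2S,3R)-2-[4-(benzyloxy)-3-methoxyphenyl]-5-(bromomethyl)-3-[(tert-butyldiphenylsilyloxy)methyl]-7-methoxy-2,3-dihydrobenzofuran | BrCc1cc(OC)c2c(c1)[C@H](CO[Si](c1ccccc1)(c1ccccc1)C(C)(C)C)[C@@H](c1ccc(OCc3ccccc3)c(OC)c1)O2 | intermediate
13 | 4-(tert-butoxy)-4-oxobutanoic acid | CC(C)(C)OC(=O)CCC(=O)O | starting material
14 | (R)-4-benzyloxazolidin-2-one | O=C1N[C@H](Cc2ccccc2)CO1 | starting material
15 | 4-(tert-butoxy)-4-oxobutanoic pivalic anhydride | CC(C)(C)OC(=O)CCC(=O)OC(=O)C(C)(C)C | intermediate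
16 | tert-butyl 4-[(4R)-4-benzyl-2-oxooxazolidin-3-yl]-4-oxobutanoate | CC(C)(C)OC(=O)CCC(=O)N1[C@H](Cc2ccccc2)COC1=O | intermediate
17 | tert-butyl (3R)-4-[(4R)-4-benzyl-2-oxooxazolidin-3-yl]-3-{[(2S,3R)-2-[4-(benzyloxy)-3-methoxyphenyl]-3-[(tert-butyldiphenylsilyloxy)methyl]-7-methoxy-2,3-dihydrobenzofuran-5-yl]methyl}-4-oxobutanoate | O=C1OC[C@@H](Cc2ccccc2)N1C(=O)[C@@H](CC(=O)OC(C)(C)C)Cc1cc(OC)c2c(c1)[C@H](CO[Si](c1ccccc1)(c1ccccc1)C(C)(C)C)[C@@H](c1ccc(OCc3ccccc3)c(OC)c1)O2 | intermediate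
18 | tert-butyl (3R)-4-hydroxy-3-{[(2S,3R)-2-[4-(benzyloxy)-3-methoxyphenyl]-3-[(tert-butyldiphenylsilyloxy)methyl]-7-methoxy-2,3-dihydrobenzofuran-5-yl]methyl}butanoate | OC[C@@H](CC(=O)OC(C)(C)C)Cc1cc(OC)c2c(c1)[C@H](CO[Si](c1ccccc1)(c1ccccc1)C(C)(C)C)[C@@H](c1ccc(OCc3ccccc3)c(OC)c1)O2 | intermediate
19 | (4R)-4-{[(2S,3R)-2-[4-(benzyloxy)-3-methoxyphenyl]-3-[(tert-butyldiphenylsilyloxy)methyl]-7-methoxy-2,3-dihydrobenzofuran-5-yl]methyl}dihydrofuran-2(3H)-one | O=C1OC[C@@H](C1)Cc1cc(OC)c2c(c1)[C@H](CO[Si](c1ccccc1)(c1ccccc1)C(C)(C)C)[C@@H](c1ccc(OCc3ccccc3)c(OC)c1)O2 | intermediate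
20 | methyl 4-hydroxy-3-methoxybenzoate (methyl vanillate) | COC(=O)c1ccc(O)c(OC)c1 | starting material
21 | methyl 4-(allyloxy)-3-methoxybenzoate | COC(=O)c1ccc(OCC=C)c(OC)c1 | intermediate
22 | methyl 3-allyl-4-hydroxy-5-methoxybenzoate | COC(=O)c1cc(CC=C)c(O)c(OC)c1 | intermediate
23 | methyl 3-allyl-4-(benzyloxy)-5-methoxybenzoate | COC(=O)c1cc(CC=C)c(OCc2ccccc2)c(OC)c1 | intermediate
24 | methyl 4-(benzyloxy)-3-methoxy-5-(2-oxoethyl)benzoate | COC(=O)c1cc(CC=O)c(OCc2ccccc2)c(OC)c1 | intermediate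
25 | 2-[2-(benzyloxy)-3-methoxy-5-(methoxycarbonyl)phenyl]acetic acid | COC(=O)c1cc(CC(=O)O)c(OCc2ccccc2)c(OC)c1 | intermediate
26 | (S)-4-benzyloxazolidin-2-one | O=C1N[C@@H](Cc2ccccc2)CO1 | starting material
27 | 2-[2-(benzyloxy)-3-methoxy-5-(methoxycarbonyl)phenyl]acetic pivalic anhydride | COC(=O)c1cc(CC(=O)OC(=O)C(C)(C)C)c(OCc2ccccc2)c(OC)c1 | intermediate
28 | methyl 3-{2-[(4S)-4-benzyl-2-oxooxazolidin-3-yl]-2-oxoethyl}-4-(benzyloxy)-5-methoxybenzoate | COC(=O)c1cc(CC(=O)N2[C@@H](Cc3ccccc3)COC2=O)c(OCc2ccccc2)c(OC)c1 | intermediate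
29 | 4-(benzyloxy)-3-methoxybenzaldehyde | COc1cc(C=O)ccc1OCc1ccccc1 | starting material
30 | trimethylsilyl ether of 31 | COc1cc([C@@H](O[Si](C)(C)C)[C@H](C(=O)N2[C@@H](Cc3ccccc3)COC2=O)c2cc(C(=O)OC)cc(OC)c2OCc2ccccc2)ccc1OCc1ccccc1 | intermediate
31 | methyl 3-{(2R,3S)-1-[(4S)-4-benzyl-2-oxooxazolidin-3-yl]-3-[4-(benzyloxy)-3-methoxyphenyl]-3-hydroxy-1-oxopropan-2-yl}-4-(benzyloxy)-5-methoxybenzoate | COc1cc([C@@H](O)[C@H](C(=O)N2[C@@H](Cc3ccccc3)COC2=O)c2cc(C(=O)OC)cc(OC)c2OCc2ccccc2)ccc1OCc1ccccc1 | intermediate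
32 | methyl 4-(benzyloxy)-3-{(1S,2S)-1-[4-(benzyloxy)-3-methoxyphenyl]-1,3-dihydroxypropan-2-yl}-5-methoxybenzoate | COc1cc([C@@H](O)[C@H](CO)c2cc(C(=O)OC)cc(OC)c2OCc2ccccc2)ccc1OCc1ccccc1 | intermediate
33 | methyl 4-(benzyloxy)-3-{(1S,2S)-1-[4-(benzyloxy)-3-methoxyphenyl]-1,3-bis(tert-butyldimethylsilyloxy)propan-2-yl}-5-methoxybenzoate | COc1cc([C@@H](O[Si](C)(C)C(C)(C)C)[C@H](CO[Si](C)(C)C(C)(C)C)c2cc(C(=O)OC)cc(OC)c2OCc2ccccc2)ccc1OCc1ccccc1 | intermediate
34 | {4-(benzyloxy)-3-[(1S,2S)-1-[4-(benzyloxy)-3-methoxyphenyl]-1,3-bis(tert-butyldimethylsilyloxy)propan-2-yl]-5-methoxyphenyl}methanol | COc1cc([C@@H](O[Si](C)(C)C(C)(C)C)[C@H](CO[Si](C)(C)C(C)(C)C)c2cc(CO)cc(OC)c2OCc2ccccc2)ccc1OCc1ccccc1 | intermediate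
35 | (1S,2S)-2-[2-(benzyloxy)-5-(bromomethyl)-3-methoxyphenyl]-1-[4-(benzyloxy)-3-methoxyphenyl]-1,3-bis(tert-butyldimethylsilyloxy)propane | COc1cc([C@@H](O[Si](C)(C)C(C)(C)C)[C@H](CO[Si](C)(C)C(C)(C)C)c2cc(CBr)cc(OC)c2OCc2ccccc2)ccc1OCc1ccccc1 | intermediate
36 | fully protected lactone: (3R,4R)-3-{4-(benzyloxy)-3-[(1S,2S)-1-[4-(benzyloxy)-3-methoxyphenyl]-1,3-bis(tert-butyldimethylsilyloxy)propan-2-yl]-5-methoxybenzyl}-4-{[(2S,3R)-2-[4-(benzyloxy)-3-methoxyphenyl]-3-[(tert-butyldiphenylsilyloxy)methyl]-7-methoxy-2,3-dihydrobenzofuran-5-yl]methyl}dihydrofuran-2(3H)-one | COc1cc([C@@H](O[Si](C)(C)C(C)(C)C)[C@H](CO[Si](C)(C)C(C)(C)C)c2cc(C[C@H]3C(=O)OC[C@@H]3Cc3cc(OC)c4c(c3)[C@H](CO[Si](c3ccccc3)(c3ccccc3)C(C)(C)C)[C@@H](c3ccc(OCc5ccccc5)c(OC)c3)O4)cc(OC)c2OCc2ccccc2)ccc1OCc1ccccc1 | intermediate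
37 | tri-O-benzyl triol: (3R,4R)-3-{4-(benzyloxy)-3-[(1S,2S)-1-[4-(benzyloxy)-3-methoxyphenyl]-1,3-dihydroxypropan-2-yl]-5-methoxybenzyl}-4-{[(2S,3R)-2-[4-(benzyloxy)-3-methoxyphenyl]-3-(hydroxymethyl)-7-methoxy-2,3-dihydrobenzofuran-5-yl]methyl}dihydrofuran-2(3H)-one | COc1cc([C@@H](O)[C@H](CO)c2cc(C[C@H]3C(=O)OC[C@@H]3Cc3cc(OC)c4c(c3)[C@H](CO)[C@@H](c3ccc(OCc5ccccc5)c(OC)c3)O4)cc(OC)c2OCc2ccccc2)ccc1OCc1ccccc1 | intermediate
38 | CNP0186558.2: (3R,4R)-3-{3-[(1S,2S)-1,3-dihydroxy-1-(4-hydroxy-3-methoxyphenyl)propan-2-yl]-4-hydroxy-5-methoxybenzyl}-4-{[(2S,3R)-2-(4-hydroxy-3-methoxyphenyl)-3-(hydroxymethyl)-7-methoxy-2,3-dihydrobenzofuran-5-yl]methyl}dihydrofuran-2(3H)-one | COc1cc([C@@H](O)[C@H](CO)c2cc(C[C@H]3C(=O)OC[C@@H]3Cc3cc(OC)c4c(c3)[C@H](CO)[C@@H](c3ccc(O)c(OC)c3)O4)cc(OC)c2O)ccc1O | target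

## Step count and risks

Total step count: 24.
Longest linear sequence: 13 steps (steps 1–8, 10, 11, 22–24; the sequence of steps 12–24 is equally long).

Steps most likely to fail:

Step 4. The oxidative ring contraction may be diverted by migration of the C2 aryl group (isoflavone pathway), by elimination to the flavone, or by acid-induced ring opening that erodes the C2 configuration. The fallback keeps a ring contraction but moves it to the alkene oxidation level; it sets out from 6 and rejoins the route at 8. Reduction of 6 with NaBH4 (MeOH/THF, 0 °C) should give the cis-flavan-4-ol (2S,4S)-2-[4-(benzyloxy)-3-methoxyphenyl]-6-bromo-8-methoxychroman-4-ol F1. Acid-catalysed dehydration (p-TsOH, toluene, 60 °C) should give the flav-3-ene (2S)-2-[4-(benzyloxy)-3-methoxyphenyl]-6-bromo-8-methoxy-2H-chromene F2. Oxidative rearrangement of this cyclic styrene-type alkene with thallium(III) nitrate (or PhI(OH)OTs) in methanol contracts the ring, by the same 1,2-shift of the ring-fusion carbon, to the trans acetal (2S,3S)-2-[4-(benzyloxy)-3-methoxyphenyl]-5-bromo-3-(dimethoxymethyl)-7-methoxy-2,3-dihydrobenzofuran F3. Mild aqueous acid releases the aldehyde (2S,3S)-2-[4-(benzyloxy)-3-methoxyphenyl]-5-bromo-7-methoxy-2,3-dihydrobenzofuran-3-carbaldehyde F4, and NaBH4 reduction gives alcohol 8.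

Step 17. The anti-aldol may give poor diastereoselectivity, or the adduct may epimerise at the acidic α-aryl centre under the amine base. The fallback sets out from acid 25 and auxiliary 14 and rejoins the route at 33. Acylation of 14 with 25 as in step 16 gives methyl 3-{2-[(4R)-4-benzyl-2-oxooxazolidin-3-yl]-2-oxoethyl}-4-(benzyloxy)-5-methoxybenzoate F5. Its dibutylboron Z-enolate (Bu2BOTf, i-Pr2NEt, CH2Cl2, −78 °C) should add to aldehyde 29 through the closed Zimmerman–Traxler transition state to give the Evans syn adduct, the (2R,3R)-(4R)-imide F6, which has the required configuration at the α-aryl carbon and the wrong one at the carbinol carbon. LiBH4 gives the syn diol methyl 4-(benzyloxy)-3-{(1R,2S)-1-[4-(benzyloxy)-3-methoxyphenyl]-1,3-dihydroxypropan-2-yl}-5-methoxybenzoate F7, and TBSCl/imidazole silylates only the primary alcohol to give the mono-silyl ether F8. Dess–Martin oxidation gives the aryl ketone methyl 4-(benzyloxy)-3-{(2S)-1-[4-(benzyloxy)-3-methoxyphenyl]-3-(tert-butyldimethylsilyloxy)-1-oxopropan-2-yl}-5-methoxybenzoate F9. Reagent-controlled reduction with Me-CBS/BH3·SMe2 (one catalyst enantiomer, chosen so that the S carbinol centre is formed), in which the aryl group acts as the large substituent, should give the anti (1S,2S) alcohol F10, which is silylated (TBSOTf, 2,6-lutidine) to 33.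

Step 3. The conjugate arylation may give insufficient enantioselectivity, or may stall through protodeboronation of the electron-rich boronic acid or ring opening of the product. The fallback sets out from 2 and rejoins the route at 6. Claisen–Schmidt condensation of 2 with aldehyde 29 (KOH, EtOH, rt) gives the chalcone (E)-3-[4-(benzyloxy)-3-methoxyphenyl]-1-(5-bromo-2-hydroxy-3-methoxyphenyl)prop-2-en-1-one F11, which cyclises (NaOAc, EtOH, reflux) to the racemic flavanone 2-[4-(benzyloxy)-3-methoxyphenyl]-6-bromo-8-methoxychroman-4-one F12. Kinetic resolution by asymmetric transfer hydrogenation (RuCl(p-cymene)[(R,R)-TsDPEN], HCO2H/Et3N, EtOAc) should reduce the (2R) enantiomer to the cis-flavan-4-ol (2R,4R)-2-[4-(benzyloxy)-3-methoxyphenyl]-6-bromo-8-methoxychroman-4-ol F13 and leave (2S)-flavanone 6, which is separated by chromatography.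

Further compounds
F1 | step 4 | (2S,4S)-2-[4-(benzyloxy)-3-methoxyphenyl]-6-bromo-8-methoxychroman-4-ol | O[C@H]1C[C@@H](c2ccc(OCc3ccccc3)c(OC)c2)Oc2c(OC)cc(Br)cc21
F2 | step 4 | (2S)-2-[4-(benzyloxy)-3-methoxyphenyl]-6-bromo-8-methoxy-2H-chromene | C1=C[C@@H](c2ccc(OCc3ccccc3)c(OC)c2)Oc2c(OC)cc(Br)cc21
F3 | step 4 | (2S,3S)-2-[4-(benzyloxy)-3-methoxyphenyl]-5-bromo-3-(dimethoxymethyl)-7-methoxy-2,3-dihydrobenzofuran | Brc1cc(OC)c2c(c1)[C@H](C(OC)OC)[C@@H](c1ccc(OCc3ccccc3)c(OC)c1)O2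
F4 | step 4 | (2S,3S)-2-[4-(benzyloxy)-3-methoxyphenyl]-5-bromo-7-methoxy-2,3-dihydrobenzofuran-3-carbaldehyde | Brc1cc(OC)c2c(c1)[C@H](C=O)[C@@H](c1ccc(OCc3ccccc3)c(OC)c1)O2
F5 | step 17 | methyl 3-{2-[(4R)-4-benzyl-2-oxooxazolidin-3-yl]-2-oxoethyl}-4-(benzyloxy)-5-methoxybenzoate | COC(=O)c1cc(CC(=O)N2[C@H](Cc3ccccc3)COC2=O)c(OCc2ccccc2)c(OC)c1
F6 | step 17 | methyl 3-{(2R,3R)-1-[(4R)-4-benzyl-2-oxooxazolidin-3-yl]-3-[4-(benzyloxy)-3-methoxyphenyl]-3-hydroxy-1-oxopropan-2-yl}-4-(benzyloxy)-5-methoxybenzoate | COc1cc([C@H](O)[C@H](C(=O)N2[C@H](Cc3ccccc3)COC2=O)c2cc(C(=O)OC)cc(OC)c2OCc2ccccc2)ccc1OCc1ccccc1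
F7 | step 17 | methyl 4-(benzyloxy)-3-{(1R,2S)-1-[4-(benzyloxy)-3-methoxyphenyl]-1,3-dihydroxypropan-2-yl}-5-methoxybenzoate | COc1cc([C@H](O)[C@H](CO)c2cc(C(=O)OC)cc(OC)c2OCc2ccccc2)ccc1OCc1ccccc1
F8 | step 17 | methyl 4-(benzyloxy)-3-{(1R,2S)-1-[4-(benzyloxy)-3-methoxyphenyl]-3-(tert-butyldimethylsilyloxy)-1-hydroxypropan-2-yl}-5-methoxybenzoate | COc1cc([C@H](O)[C@H](CO[Si](C)(C)C(C)(C)C)c2cc(C(=O)OC)cc(OC)c2OCc2ccccc2)ccc1OCc1ccccc1
F9 | step 17 | methyl 4-(benzyloxy)-3-{(2S)-1-[4-(benzyloxy)-3-methoxyphenyl]-3-(tert-butyldimethylsilyloxy)-1-oxopropan-2-yl}-5-methoxybenzoate | COc1cc(C(=O)[C@H](CO[Si](C)(C)C(C)(C)C)c2cc(C(=O)OC)cc(OC)c2OCc2ccccc2)ccc1OCc1ccccc1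
F10 | step 17 | methyl 4-(benzyloxy)-3-{(1S,2S)-1-[4-(benzyloxy)-3-methoxyphenyl]-3-(tert-butyldimethylsilyloxy)-1-hydroxypropan-2-yl}-5-methoxybenzoate | COc1cc([C@@H](O)[C@H](CO[Si](C)(C)C(C)(C)C)c2cc(C(=O)OC)cc(OC)c2OCc2ccccc2)ccc1OCc1ccccc1
F11 | step 3 | (E)-3-[4-(benzyloxy)-3-methoxyphenyl]-1-(5-bromo-2-hydroxy-3-methoxyphenyl)prop-2-en-1-one | COc1cc(/C=C/C(=O)c2cc(Br)cc(OC)c2O)ccc1OCc1ccccc1
F12 | step 3 | racemic 2-[4-(benzyloxy)-3-methoxyphenyl]-6-bromo-8-methoxychroman-4-one | O=C1CC(c2ccc(OCc3ccccc3)c(OC)c2)Oc2c(OC)cc(Br)cc21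
F13 | step 3 | (2R,4R)-2-[4-(benzyloxy)-3-methoxyphenyl]-6-bromo-8-methoxychroman-4-ol | O[C@@H]1C[C@H](c2ccc(OCc3ccccc3)c(OC)c2)Oc2c(OC)cc(Br)cc21
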